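**Retrosynthetic overview**
1. The strategy rests on ring B, a fully substituted benzene (C1' CH2 bridge, C2' OH, C3' CH3, C4' OCH3, C5' butanoyl, C6' OH) whose three oxygens differ only in that C4' is methylated. Each oxygen is therefore drawn from a different building block.
2. The C5' butanoyl group is disconnected first (Houben–Hoesch acylation of the single free ring position). Ring B is then opened at C2'–C3' and C4'–C5' into 1-methoxypropyne and a 3-alkoxy-4-(ring A methyl)cyclobutenone (vinylketene benzannulation).
3. The cyclobutenone is cut into a ring A propanoyl chloride (as its ketene) and tert-butoxyethyne. The propanoic acid chain comes from formaldehyde and Meldrum's acid on butanoylated 2-methylphloroglucinol.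
4. Ring order: ring A is present from the start and fully substituted before coupling, the four-membered ring is made next, and ring B is formed last.

Key step: step 9

Remark (assumption): the C6' oxygen is carried as a tert-butyl ether delivered by tert-butoxyethyne, because this ynol ether is an accessible, storable reagent that cycloadds to ketenes, and the tert-butyl group is removed by acid without touching the C4' methyl ether. Both ynol ethers are prepared (steps 6 and 8).
Numbering: ring A C1 butanoyl, C2 OH, C3 CH3, C4 OH, C5 CH2 bridge, C6 OH; ring B as in line 1.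

**Step 1**
Reactants: 1 2-methylphloroglucinol; 2 butanoyl chloride
Product: 3 1-(2,4,6-trihydroxy-3-methylphenyl)butan-1-one
Conditions: AlCl3, PhNO2, rt → 60 °C; aq. HCl work-up
Reagents that add atoms: none
Why: Friedel–Crafts C-acylation of a phloroglucinol; the two free ring positions of 1 are equivalent and the chelated aryl ketone deactivates the ring against a second acylation.

**Step 2**
Reactants: 3 1-(2,4,6-trihydroxy-3-methylphenyl)butan-1-one; 4 formaldehyde; 5 Meldrum's acid
Product: 9 6-butanoyl-5,7-dihydroxy-8-methyl-3,4-dihydro-2H-chromen-2-one, via 5-methylidene Meldrum's acid 6 (not isolated), via Michael adduct 7 (not isolated), via 2-oxochromane-3-carboxylic acid 8 (not isolated)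
Conditions: 5 (1.5 equiv), 37% aq. CH2O, pyridine, rt (premix); then 3, 90 °C
Reagents that add atoms: none
Why: Knoevenagel condensation gives acceptor 6, the only free ring carbon of 3 (C5) adds in a Michael reaction, and the non-chelated C4 hydroxyl opens the dioxanedione with loss of acetone and then CO2, a known three-component dihydrocoumarin synthesis; a lactone closed through the C6 hydroxyl instead would converge in step 3.

**Step 3**
Reactants: 9 6-butanoyl-5,7-dihydroxy-8-methyl-3,4-dihydro-2H-chromen-2-one
Product: 11 benzyl 3-[2,4,6-tris(benzyloxy)-3-butanoyl-5-methylphenyl]propanoate, via ring-opened trihydroxy acid 10 (not isolated)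
Conditions: KOH, H2O/THF, rt; evaporate; then BnBr (excess), K2CO3, n-Bu4NI (cat.), DMF, 60 °C
Reagents that add atoms: potassium hydroxide, [K+].[OH-]; benzyl bromide, BrCc1ccccc1
Why: Hydroxide opens the aryl lactone and Williamson benzylation in a polar aprotic solvent then caps the three phenoxides and the carboxylate on oxygen, so re-lactonization is no longer possible.

**Step 4**
Reactants: 11 benzyl 3-[2,4,6-tris(benzyloxy)-3-butanoyl-5-methylphenyl]propanoate
Product: 12 3-[2,4,6-tris(benzyloxy)-3-butanoyl-5-methylphenyl]propanoic acid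
Conditions: LiOH, THF/MeOH/H2O, 40 °C; then 1 M HCl to pH 3
Reagents that add atoms: lithium hydroxide, [Li+].[OH-]
Why: Saponification of the unhindered benzyl ester; aryl benzyl ethers and the hindered aryl ketone are inert to hydroxide.

**Step 5**
Reactants: 12 3-[2,4,6-tris(benzyloxy)-3-butanoyl-5-methylphenyl]propanoic acid
Product: 13 3-[2,4,6-tris(benzyloxy)-3-butanoyl-5-methylphenyl]propanoyl chloride
Conditions: (COCl)2, DMF (cat.), CH2Cl2, 0 °C → rt; evaporate, use crude and cold
Reagents that add atoms: oxalyl chloride, O=C(Cl)C(=O)Cl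
Why: Standard acid chloride formation through the chloroiminium catalyst; the fully substituted ring A cannot undergo intramolecular acylation, and without a Lewis acid the ortho benzyl ethers should not be displaced.

**Step 6**
Reactants: 14 trichloroethylene; 15 potassium tert-butoxide
Product: 18 tert-butoxyethyne, via (E)-1-tert-butoxy-1,2-dichloroethene 16 (not isolated), via lithium tert-butoxyacetylide 17 (not isolated)
Conditions: THF, −20 °C → rt; then n-BuLi (2.2 equiv), −78 → −40 °C; then sat. aq. NH4Cl, −78 °C; used as a dried, titrated solution kept cold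
Reagents that add atoms: none
Why: The known one-pot route to alkoxyacetylenes: alkoxide addition to trichloroethylene gives the dichlorovinyl ether, which n-BuLi converts by elimination and chlorine–lithium exchange into the lithium alkoxyacetylide that is protonated.

**Step 7**
Reactants: 13 3-[2,4,6-tris(benzyloxy)-3-butanoyl-5-methylphenyl]propanoyl chloride; 18 tert-butoxyethyne
Product: 20 racemic 4-{[2,4,6-tris(benzyloxy)-3-butanoyl-5-methylphenyl]methyl}-3-tert-butoxycyclobut-2-en-1-one, via ketene 19 (not isolated)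
Conditions: 18 (3 equiv), Et3N, THF/CH2Cl2, 0 °C, slow addition of 13; then rt
Reagents that add atoms: none
Why: Dehydrochlorination gives aldoketene 19, which undergoes the known [2+2] cycloaddition with an alkoxyacetylene; the nucleophilic terminal carbon of 18 bonds to the ketene carbonyl carbon, so the alkoxy group lands on C3, C2 keeps its hydrogen and the ring A methyl group sits on C4, whose new stereocentre is formed racemic and is lost in step 9.

**Step 8**
Reactants: 21 chloroacetaldehyde dimethyl acetal; 22 iodomethane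
Product: 24 1-methoxypropyne, via sodium methoxyacetylide 23 (not isolated)
Conditions: NaNH2 (3 equiv), liq. NH3, −33 °C; then MeI, −60 → −33 °C; distil
Reagents that add atoms: none
Why: Double elimination (methanol, then HCl) from the chloroacetal with NaNH2 gives the sodium alkoxyacetylide, which is C-methylated in liquid ammonia, the standard preparation of 1-alkoxy-1-alkynes.

**Step 9**
Reactants: 20 racemic 4-{[2,4,6-tris(benzyloxy)-3-butanoyl-5-methylphenyl]methyl}-3-tert-butoxycyclobut-2-en-1-one; 24 1-methoxypropyne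
Product: 29 1-{2,4,6-tris(benzyloxy)-3-[(6-tert-butoxy-2-hydroxy-4-methoxy-3-methylphenyl)methyl]-5-methylphenyl}butan-1-one, via vinylketene 25 (not isolated), via 4-alkenylcyclobutenone 26 (not isolated), via dienylketene 27 (not isolated), via cyclohexa-2,4-dienone 28 (not isolated)
Conditions: 24 (2 equiv), toluene, sealed tube, 80 → 110 °C
Reagents that add atoms: none
Why: Thermal four-electron electrocyclic opening of 20, with the C4 arylmethyl group rotating outward, gives alkoxyvinylketene 25; the methyl-bearing nucleophilic carbon of 24 attacks the ketene carbonyl carbon and [2+2] cycloaddition across the ketene C=C gives cyclobutenone 26, forming C2'–C3' and C4'–C5'. A second four-electron opening gives dienylketene 27, which closes ring B by six-electron electrocyclization (the C1–C4 bond broken in 20 is re-formed as C1'–C2'), and cyclohexadienone 28 tautomerizes to phenol 29. The closest known reaction type is the Danheiser benzannulation of cyclobutenones, including 3-oxygenated ones, with alkoxy- and silyloxyalkynes. No stereocentre is created, since the racemic C4 centre of 20 becomes the aromatic carbon C1'. The selectivity needed is the regiochemistry of the [2+2] step, which decides that the methoxy group lands on C4'; it is secured by the polarization of the ynol ether, whose carbon remote from oxygen is the nucleophile, so the ketene oxygen becomes the C2' hydroxyl, the cyclobutenone oxygen the C6' tert-butyl ether, and C5' stays unsubstituted. Only the dienylketene with the alkenyl group turned inward can cyclize, but opening of 26 is reversible, so the cascade should funnel to 29.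

**Step 10**
Reactants: 29 1-{2,4,6-tris(benzyloxy)-3-[(6-tert-butoxy-2-hydroxy-4-methoxy-3-methylphenyl)methyl]-5-methylphenyl}butan-1-one
Product: 30 1-{2,4,6-tris(benzyloxy)-3-[(2,6-dihydroxy-4-methoxy-3-methylphenyl)methyl]-5-methylphenyl}butan-1-one
Conditions: TFA/CH2Cl2 (1:4), 0 °C, short reaction time
Reagents that add atoms: none
Why: Acidolysis of the aryl tert-butyl ether through the tert-butyl cation (lost as isobutene) is much faster than cleavage of aryl methyl or benzyl ethers, which frees only the C6' hydroxyl.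

**Step 11**
Reactants: 30 1-{2,4,6-tris(benzyloxy)-3-[(2,6-dihydroxy-4-methoxy-3-methylphenyl)methyl]-5-methylphenyl}butan-1-one; 31 butanenitrile
Product: 33 1-{2,4,6-tris(benzyloxy)-3-[(3-butanoyl-2,6-dihydroxy-4-methoxy-5-methylphenyl)methyl]-5-methylphenyl}butan-1-one, via ketimine hydrochloride 32 (not isolated)
Conditions: ZnCl2, HCl (g), Et2O, 0 °C; then H2O, 90 °C
Reagents that add atoms: water, O
Why: Houben–Hoesch acylation of a phloroglucinol monomethyl ether; C5' is the only free aromatic position in the molecule and is activated by the ortho C6' hydroxyl, the ortho C4' methoxy and the para C2' hydroxyl, and the ketimine salt hydrolyses to the ketone while the benzyl ethers tolerate HCl in ether at 0 °C.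

**Step 12**
Reactants: 33 1-{2,4,6-tris(benzyloxy)-3-[(3-butanoyl-2,6-dihydroxy-4-methoxy-5-methylphenyl)methyl]-5-methylphenyl}butan-1-one
Product: 34 1-{3-[(3-butanoyl-2,6-dihydroxy-4-methoxy-5-methylphenyl)methyl]-2,4,6-trihydroxy-5-methylphenyl}butan-1-one (target)
Conditions: H2 (1 atm), Pd/C, EtOAc/MeOH, rt
Reagents that add atoms: none
Why: Hydrogenolysis of the three aryl benzyl ethers; the hydrogen-bonded ortho-hydroxyaryl ketones, the methyl ether and the diarylmethane are stable under these conditions.

**Compound list**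
1 | 2-methylphloroglucinol (2-methylbenzene-1,3,5-triol) | Cc1c(O)cc(O)cc1O | starting material
2 | butanoyl chloride | CCCC(=O)Cl | starting material
3 | 1-(2,4,6-trihydroxy-3-methylphenyl)butan-1-one | CCCC(=O)c1c(O)c(C)c(O)cc1O | intermediate
4 | formaldehyde | C=O | starting material
5 | Meldrum's acid (2,2-dimethyl-1,3-dioxane-4,6-dione) | CC1(C)OC(=O)CC(=O)O1 | starting material
6 | 2,2-dimethyl-5-methylidene-1,3-dioxane-4,6-dione (not isolated) | C=C1C(=O)OC(C)(C)OC1=O | intermediate
7 | 5-[(3-butanoyl-2,4,6-trihydroxy-5-methylphenyl)methyl]-2,2-dimethyl-1,3-dioxane-4,6-dione (not isolated) | CCCC(=O)c1c(O)c(C)c(O)c(CC2C(=O)OC(C)(C)OC2=O)c1O | intermediate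
8 | racemic 6-butanoyl-5,7-dihydroxy-8-methyl-2-oxo-3,4-dihydro-2H-chromene-3-carboxylic acid (not isolated) | CCCC(=O)c1c(O)c(C)c2OC(=O)C(C(=O)O)Cc2c1O | intermediate
9 | 6-butanoyl-5,7-dihydroxy-8-methyl-3,4-dihydro-2H-chromen-2-one | CCCC(=O)c1c(O)c(C)c2OC(=O)CCc2c1O | intermediate
10 | 3-(3-butanoyl-2,4,6-trihydroxy-5-methylphenyl)propanoic acid, formed as its potassium salt (not isolated) | CCCC(=O)c1c(O)c(C)c(O)c(CCC(=O)O)c1O | intermediate
11 | benzyl 3-[2,4,6-tris(benzyloxy)-3-butanoyl-5-methylphenyl]propanoate | CCCC(=O)c1c(OCc2ccccc2)c(C)c(OCc2ccccc2)c(CCC(=O)OCc2ccccc2)c1OCc1ccccc1 | intermediate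
12 | 3-[2,4,6-tris(benzyloxy)-3-butanoyl-5-methylphenyl]propanoic acid | CCCC(=O)c1c(OCc2ccccc2)c(C)c(OCc2ccccc2)c(CCC(=O)O)c1OCc1ccccc1 | intermediate
13 | 3-[2,4,6-tris(benzyloxy)-3-butanoyl-5-methylphenyl]propanoyl chloride | CCCC(=O)c1c(OCc2ccccc2)c(C)c(OCc2ccccc2)c(CCC(=O)Cl)c1OCc1ccccc1 | intermediate
14 | trichloroethylene (1,1,2-trichloroethene) | ClC=C(Cl)Cl | starting material
15 | potassium tert-butoxide | CC(C)(C)[O-].[K+] | starting material
16 | (E)-1-tert-butoxy-1,2-dichloroethene (not isolated) | Cl/C(OC(C)(C)C)=C/Cl | intermediate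
17 | lithium tert-butoxyacetylide (not isolated) | [Li]C#COC(C)(C)C | intermediate
18 | tert-butoxyethyne | C#COC(C)(C)C | intermediate
19 | 3-[2,4,6-tris(benzyloxy)-3-butanoyl-5-methylphenyl]prop-1-en-1-one, the ketene (not isolated) | CCCC(=O)c1c(OCc2ccccc2)c(C)c(OCc2ccccc2)c(CC=C=O)c1OCc1ccccc1 | intermediate
20 | racemic 4-{[2,4,6-tris(benzyloxy)-3-butanoyl-5-methylphenyl]methyl}-3-tert-butoxycyclobut-2-en-1-one | O=C1C=C(OC(C)(C)C)C1Cc1c(OCc2ccccc2)c(C)c(OCc2ccccc2)c(C(=O)CCC)c1OCc1ccccc1 | intermediate
21 | chloroacetaldehyde dimethyl acetal (2-chloro-1,1-dimethoxyethane) | COC(CCl)OC | starting material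
22 | iodomethane | CI | starting material
23 | sodium methoxyacetylide (not isolated) | [Na]C#COC | intermediate
24 | 1-methoxypropyne | CC#COC | intermediate
25 | (3Z)-5-[2,4,6-tris(benzyloxy)-3-butanoyl-5-methylphenyl]-3-tert-butoxypenta-1,3-dien-1-one, the vinylketene (not isolated) | O=C=C/C(OC(C)(C)C)=C/Cc1c(OCc2ccccc2)c(C)c(OCc2ccccc2)c(C(=O)CCC)c1OCc1ccccc1 | intermediate
26 | racemic 4-{(1Z)-3-[2,4,6-tris(benzyloxy)-3-butanoyl-5-methylphenyl]-1-tert-butoxyprop-1-en-1-yl}-3-methoxy-2-methylcyclobut-2-en-1-one (not isolated) | O=C1C(C)=C(OC)C1/C(OC(C)(C)C)=C/Cc1c(OCc2ccccc2)c(C)c(OCc2ccccc2)c(C(=O)CCC)c1OCc1ccccc1 | intermediate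
27 | (3E,5Z)-7-[2,4,6-tris(benzyloxy)-3-butanoyl-5-methylphenyl]-5-tert-butoxy-3-methoxy-2-methylhepta-1,3,5-trien-1-one, the dienylketene (not isolated) | O=C=C(C)/C(OC)=C\C(OC(C)(C)C)=C\Cc1c(OCc2ccccc2)c(C)c(OCc2ccccc2)c(C(=O)CCC)c1OCc1ccccc1 | intermediate
28 | racemic 6-{[2,4,6-tris(benzyloxy)-3-butanoyl-5-methylphenyl]methyl}-5-tert-butoxy-3-methoxy-2-methylcyclohexa-2,4-dien-1-one (not isolated) | O=C1C(C)=C(OC)C=C(OC(C)(C)C)C1Cc1c(OCc2ccccc2)c(C)c(OCc2ccccc2)c(C(=O)CCC)c1OCc1ccccc1 | intermediate
29 | 1-{2,4,6-tris(benzyloxy)-3-[(6-tert-butoxy-2-hydroxy-4-methoxy-3-methylphenyl)methyl]-5-methylphenyl}butan-1-one | CCCC(=O)c1c(OCc2ccccc2)c(C)c(OCc2ccccc2)c(Cc2c(O)c(C)c(OC)cc2OC(C)(C)C)c1OCc1ccccc1 | intermediate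
30 | 1-{2,4,6-tris(benzyloxy)-3-[(2,6-dihydroxy-4-methoxy-3-methylphenyl)methyl]-5-methylphenyl}butan-1-one | CCCC(=O)c1c(OCc2ccccc2)c(C)c(OCc2ccccc2)c(Cc2c(O)c(C)c(OC)cc2O)c1OCc1ccccc1 | intermediate
31 | butanenitrile | CCCC#N | starting material
32 | 1-{2,4,6-tris(benzyloxy)-3-[(3-butanimidoyl-2,6-dihydroxy-4-methoxy-5-methylphenyl)methyl]-5-methylphenyl}butan-1-one hydrochloride (not isolated) | CCCC(=O)c1c(OCc2ccccc2)c(C)c(OCc2ccccc2)c(Cc2c(O)c(C)c(OC)c(C(=N)CCC)c2O)c1OCc1ccccc1.Cl | intermediate
33 | 1-{2,4,6-tris(benzyloxy)-3-[(3-butanoyl-2,6-dihydroxy-4-methoxy-5-methylphenyl)methyl]-5-methylphenyl}butan-1-one | CCCC(=O)c1c(OCc2ccccc2)c(C)c(OCc2ccccc2)c(Cc2c(O)c(C)c(OC)c(C(=O)CCC)c2O)c1OCc1ccccc1 | intermediate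
34 | 1-{3-[(3-butanoyl-2,6-dihydroxy-4-methoxy-5-methylphenyl)methyl]-2,4,6-trihydroxy-5-methylphenyl}butan-1-one | CCCC(=O)c1c(O)c(C)c(O)c(Cc2c(O)c(C)c(OC)c(C(=O)CCC)c2O)c1O | target

**Step count and risks**
Total step count: 12 (ten in the main line and one for each ynol ether).
Longest linear sequence: 10 steps (1–5, 7, 9–12).

Steps most likely to fail:

1. Step 9. The vinylketene may be consumed by dimerization or by O-acylation of the product phenol before the [2+2] step occurs. The vinylogous tert-butyl ester may lose isobutene on heating. The second ring opening may stall. Fallback (sets out from 3, returns at 34): the methylene bridge would be made by the classical condensation of two acylphloroglucinols with formaldehyde. Benzylation of the two more reactive hydroxyls of 3 (BnBr, K2CO3, acetone) should give 1-[4,6-bis(benzyloxy)-2-hydroxy-3-methylphenyl]butan-1-one F1. Methylation of the remaining chelated hydroxyl next to the methyl group (MeI, K2CO3, DMF) should give 1-[4,6-bis(benzyloxy)-2-methoxy-3-methylphenyl]butan-1-one F2. Hydrogenolysis (H2, Pd/C) should give 1-(4,6-dihydroxy-2-methoxy-3-methylphenyl)butan-1-one F3. Condensation of F3 and 3 with formaldehyde (aq. KOH, rt) should then give 34, which would have to be separated from the two symmetrical dimers.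

2. Step 11. The acidic medium may cleave the electron-rich diarylmethane at C1' by ipso-protonation, remove benzyl ethers, or divert the nitrile to O-imidate formation. Fallback (sets out from 30, returns at 33): a three-step sequence without strong acid. Magnesium-mediated ortho-formylation (MgCl2, Et3N, paraformaldehyde, MeCN, reflux) should give 3-{[2,4,6-tris(benzyloxy)-3-butanoyl-5-methylphenyl]methyl}-2,4-dihydroxy-6-methoxy-5-methylbenzaldehyde F4. Addition of n-PrMgBr (excess, THF, −78 → 0 °C; the ring A ketone is shielded by its two ortho substituents) should give racemic 1-{2,4,6-tris(benzyloxy)-3-{[2,6-dihydroxy-3-(1-hydroxybutyl)-4-methoxy-5-methylphenyl]methyl}-5-methylphenyl}butan-1-one F5. Oxidation of the benzylic alcohol (MnO2, CH2Cl2) should give 33.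

3. Step 2. Formaldehyde may bridge two molecules of 3 at C5 faster than the Meldrum's acid adduct is formed. Fallback (sets out from 3, returns at 9): the one-carbon unit is fixed on the phenol first. Aminomethylation of 3 with Eschenmoser's salt (CH2Cl2, rt) should give 1-{3-[(dimethylamino)methyl]-2,4,6-trihydroxy-5-methylphenyl}butan-1-one F6, which leaves no free ring position for dimerization. Heating F6 with Meldrum's acid 5 (toluene, reflux) should expel dimethylamine to an ortho-quinone methide that is trapped as 7 and converges through 8 on lactone 9.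

**Further compounds**
F1 | step 9 | 1-[4,6-bis(benzyloxy)-2-hydroxy-3-methylphenyl]butan-1-one | CCCC(=O)c1c(O)c(C)c(OCc2ccccc2)cc1OCc1ccccc1
F2 | step 9 | 1-[4,6-bis(benzyloxy)-2-methoxy-3-methylphenyl]butan-1-one | CCCC(=O)c1c(OC)c(C)c(OCc2ccccc2)cc1OCc1ccccc1
F3 | step 9 | 1-(4,6-dihydroxy-2-methoxy-3-methylphenyl)butan-1-one | CCCC(=O)c1c(OC)c(C)c(O)cc1O
F4 | step 11 | 3-{[2,4,6-tris(benzyloxy)-3-butanoyl-5-methylphenyl]methyl}-2,4-dihydroxy-6-methoxy-5-methylbenzaldehyde | CCCC(=O)c1c(OCc2ccccc2)c(C)c(OCc2ccccc2)c(Cc2c(O)c(C)c(OC)c(C=O)c2O)c1OCc1ccccc1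
F5 | step 11 | racemic 1-{2,4,6-tris(benzyloxy)-3-{[2,6-dihydroxy-3-(1-hydroxybutyl)-4-methoxy-5-methylphenyl]methyl}-5-methylphenyl}butan-1-one | CCCC(=O)c1c(OCc2ccccc2)c(C)c(OCc2ccccc2)c(Cc2c(O)c(C)c(OC)c(C(O)CCC)c2O)c1OCc1ccccc1
F6 | step 2 | 1-{3-[(dimethylamino)methyl]-2,4,6-trihydroxy-5-methylphenyl}butan-1-one | CCCC(=O)c1c(O)c(C)c(O)c(CN(C)C)c1O
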